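**Strategy**

Everything rests on cutting C2–C1′, the bond between the fully substituted, oxygen-bearing C2 of the dihydropyran ring and the first CH2 of the side chain. A stereospecific lithiation–borylation makes it: the α-lithiated (S)-triisopropylbenzoate of a 4-arylbutan-2-ol (the aryl group is the future benzo ring, with chlorine at C8a) captures the primary neopentyl-glycol boronate of the complete C16 chain, whose C9′ ketone is masked as a 1,3-dithiane. 1,2-Migration forges C2–C1′ and oxidation gives the (R)-tertiary alcohol in one operation; its oxygen becomes O1 in a palladium-catalysed aryl C–O closure that leaves C2 untouched.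

Key step: step 12

Remark: chroman numbering (O1, C2, C3, C4, C4a–C8a) is used for the bicycle and primed numbers for the side chain (C1′ bonded to C2, C9′ = ketone carbon); the target is (2R) with both chain alkenes E.

**Route**

Step 1
Reactants: 1 4-chloro-3,5-dimethylphenol
Product: 2 (4-chloro-3,5-dimethylphenoxy)triisopropylsilane
Conditions: TIPSCl, imidazole, DMF, rt
Reagents that add atoms: triisopropylsilyl chloride, CC(C)[Si](Cl)(C(C)C)C(C)C
Why: O-silylation of the phenol; the hindered TIPS ether is expected to withstand the Grignard, organolithium and carbonate steps and to block lithiation ortho to oxygen.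

Step 2
Reactants: 2 (4-chloro-3,5-dimethylphenoxy)triisopropylsilane
Product: 3 [3-(bromomethyl)-4-chloro-5-methylphenoxy]triisopropylsilane
Conditions: NBS (1.0 equiv), AIBN (cat.), PhCF3, 80 °C
Reagents that add atoms: N-bromosuccinimide, O=C1CCC(=O)N1Br
Why: Wohl–Ziegler radical benzylic bromination of one of the two equivalent methyl groups, the radical chain in a non-polar solvent being expected to outrun electrophilic ring bromination.

Step 3
Reactants: 3 [3-(bromomethyl)-4-chloro-5-methylphenoxy]triisopropylsilane, 4 (R)-propylene oxide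
Product: 6 (R)-4-{2-chloro-3-methyl-5-[(triisopropylsilyl)oxy]phenyl}butan-2-ol, via benzylic Grignard reagent 5 (not isolated)
Conditions: Mg, 2-MeTHF, 0 °C; then CuI (10 mol%), 4, −30 → 0 °C
Reagents that add atoms: none
Why: Copper-catalysed SN2 opening of the epoxide at its unsubstituted carbon by the benzylic Grignard reagent, so the carbinol stereocentre is carried over unchanged from (R)-4.

Step 4
Reactants: 6 (R)-4-{2-chloro-3-methyl-5-[(triisopropylsilyl)oxy]phenyl}butan-2-ol
Product: 7 (S)-4-{2-chloro-3-methyl-5-[(triisopropylsilyl)oxy]phenyl}butan-2-yl 2,4,6-triisopropylbenzoate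
Conditions: 2,4,6-triisopropylbenzoic acid, PPh3, DIAD, THF, 0 °C → rt
Reagents that add atoms: 2,4,6-triisopropylbenzoic acid, CC(C)c1cc(C(C)C)c(C(=O)O)c(C(C)C)c1
Why: Mitsunobu esterification, which should invert the carbinol centre cleanly (SN2 on the alkoxyphosphonium ion) and so set the (S) configuration required for the key step.

Step 5
Reactants: 8 geranyl acetate
Product: 9 (2E,6E)-3,7-dimethyl-8-oxoocta-2,6-dien-1-yl acetate
Conditions: SeO2 (1.1 equiv), 95% EtOH, reflux
Reagents that add atoms: selenium dioxide, O=[Se]=O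
Why: Riley allylic oxidation, whose ene/[2,3]-sigmatropic mechanism is selective for the (E)-methyl group of the electron-rich terminal trisubstituted alkene and should deliver the (E)-enal.

Step 6
Reactants: 9 (2E,6E)-3,7-dimethyl-8-oxoocta-2,6-dien-1-yl acetate
Product: 10 (2E,6E)-7-(1,3-dithian-2-yl)-3-methylocta-2,6-dien-1-yl acetate
Conditions: HS(CH2)3SH, BF3·OEt2 (cat.), CH2Cl2, −20 → 0 °C
Reagents that add atoms: propane-1,3-dithiol, SCCCS
Why: Lewis-acid-catalysed dithioacetalisation of the aldehyde (1,2-addition favoured for the α-branched enal), which installs the acyl-anion handle that later also masks the C9′ ketone.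

Step 7
Reactants: 10 (2E,6E)-7-(1,3-dithian-2-yl)-3-methylocta-2,6-dien-1-yl acetate
Product: 11 (2E,6E)-7-(1,3-dithian-2-yl)-3-methylocta-2,6-dien-1-ol
Conditions: K2CO3 (cat.), MeOH, rt
Reagents that add atoms: none
Why: Base-catalysed transesterification (methanolysis of the acetate) frees the primary allylic alcohol without touching the dithiane.

Step 8
Reactants: 11 (2E,6E)-7-(1,3-dithian-2-yl)-3-methylocta-2,6-dien-1-ol, 12 prenyl bromide
Product: 14 (2E,6E)-3-methyl-7-[2-(3-methylbut-2-en-1-yl)-1,3-dithian-2-yl]octa-2,6-dien-1-ol, via dilithio dianion 13 (not isolated)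
Conditions: nBuLi (2.1 equiv), THF, −78 → −30 °C; then 12, −78 °C → rt
Reagents that add atoms: none
Why: Corey–Seebach umpolung, in which the alkoxide/2-lithio-1,3-dithiane dianion is expected to be C-alkylated at the dithiane carbon (α-attack of the sulfur-stabilised allyl anion, SN2 at the primary allylic bromide), creating the C9′–C10′ bond with the (E)-C7′=C8′ alkene retained.

Step 9
Reactants: 14 (2E,6E)-3-methyl-7-[2-(3-methylbut-2-en-1-yl)-1,3-dithian-2-yl]octa-2,6-dien-1-ol
Product: 15 2-[(2E,6E)-8-bromo-6-methylocta-2,6-dien-2-yl]-2-(3-methylbut-2-en-1-yl)-1,3-dithiane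
Conditions: CBr4, PPh3, CH2Cl2, 0 °C
Reagents that add atoms: carbon tetrabromide, BrC(Br)(Br)Br
Why: Appel bromination converts the primary allylic alcohol into the bromide under neutral conditions without allylic transposition.

Step 10
Reactants: 15 2-[(2E,6E)-8-bromo-6-methylocta-2,6-dien-2-yl]-2-(3-methylbut-2-en-1-yl)-1,3-dithiane, 16 bis[(pinacolato)boryl]methane
Product: 17 4,4,5,5-tetramethyl-2-{(3E,7E)-4-methyl-8-[2-(3-methylbut-2-en-1-yl)-1,3-dithian-2-yl]nona-3,7-dien-1-yl}-1,3,2-dioxaborolane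
Conditions: NaOtBu, THF, rt
Reagents that add atoms: none
Why: Alkoxide-promoted deborylative alkylation of the geminal bis(boronate), in which tert-butoxide releases an α-boryl carbanion that should displace the primary allylic bromide by SN2, adding C1′ together with its boron atom.

Step 11
Reactants: 17 4,4,5,5-tetramethyl-2-{(3E,7E)-4-methyl-8-[2-(3-methylbut-2-en-1-yl)-1,3-dithian-2-yl]nona-3,7-dien-1-yl}-1,3,2-dioxaborolane
Product: 19 5,5-dimethyl-2-{(3E,7E)-4-methyl-8-[2-(3-methylbut-2-en-1-yl)-1,3-dithian-2-yl]nona-3,7-dien-1-yl}-1,3,2-dioxaborinane, via boronic acid 18 (not isolated)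
Conditions: MeB(OH)2 (excess), 0.1 M HCl, acetone/H2O, rt, evaporate; then neopentyl glycol, MgSO4, CH2Cl2, rt
Reagents that add atoms: 2,2-dimethylpropane-1,3-diol, CC(C)(CO)CO
Why: Boronic ester transesterification driven by removal of volatile methylboronic acid pinacol ester, followed by condensation with neopentyl glycol, gives the less hindered boronate that the hindered carbenoid of the key step needs.

Step 12
Reactants: 7 (S)-4-{2-chloro-3-methyl-5-[(triisopropylsilyl)oxy]phenyl}butan-2-yl 2,4,6-triisopropylbenzoate, 19 5,5-dimethyl-2-{(3E,7E)-4-methyl-8-[2-(3-methylbut-2-en-1-yl)-1,3-dithian-2-yl]nona-3,7-dien-1-yl}-1,3,2-dioxaborinane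
Product: 23 (3R,6E,10E)-1-{2-chloro-3-methyl-5-[(triisopropylsilyl)oxy]phenyl}-3,7-dimethyl-11-[2-(3-methylbut-2-en-1-yl)-1,3-dithian-2-yl]dodeca-6,10-dien-3-ol, via lithiated benzoate 20 (not isolated), via boronate complex 21 (not isolated), via tertiary boronic ester 22 (not isolated)
Conditions: 7 (slight excess), sBuLi, TMEDA, CPME, −60 °C; then 19, −60 → 50 °C; then NaOH, H2O2, THF/H2O, 0 °C → rt
Reagents that add atoms: hydrogen peroxide, OO
Why: Lithiation–borylation: the benzoate carbonyl directs sBuLi/TMEDA to the O-bearing C–H of 7, giving the configurationally stable α-oxy-organolithium 20 with retention, which adds to the boron of 19 with retention (21); on warming, the C1′ alkyl group migrates from boron to carbon anti to the departing triisopropylbenzoate (stereoinvertive 1,2-metallate shift) to give 22, and alkaline peroxide replaces boron by OH with retention. The closest known reaction type is the lithiation–borylation of secondary dialkyl 2,4,6-triisopropylbenzoates with neopentyl-glycol boronic esters to enantioenriched tertiary boronic esters and alcohols, a process established on the 4-arylbutan-2-yl skeleton present in 7. No ring is closed in this step. The new stereocentre C2 is controlled solely by the (S) configuration of 7 and the stereospecificity of each elementary step: C1′ ends where H was and the new OH where the benzoate oxygen was, i.e. (R), and this oxygen later becomes O1. The step needs chemoselective α-deprotonation and a boronate complex that rearranges instead of reverting; this should be secured by the carbonyl-directed lithiation, the absence of H ortho to chlorine, the bulky TIPS group beside the remaining ring hydrogens, an excess of 7 over sBuLi so that no free alkyllithium meets 19, a dithiane without acidic 2-H, and the unhindered neopentyl-glycol ester.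

Step 13
Reactants: 23 (3R,6E,10E)-1-{2-chloro-3-methyl-5-[(triisopropylsilyl)oxy]phenyl}-3,7-dimethyl-11-[2-(3-methylbut-2-en-1-yl)-1,3-dithian-2-yl]dodeca-6,10-dien-3-ol
Product: 24 {[(2R)-2,8-dimethyl-2-{(3E,7E)-4-methyl-8-[2-(3-methylbut-2-en-1-yl)-1,3-dithian-2-yl]nona-3,7-dien-1-yl}chroman-6-yl]oxy}triisopropylsilane
Conditions: tBuBrettPhos Pd G3 (5 mol%), Cs2CO3, toluene, 90 °C
Reagents that add atoms: none
Why: Palladium-catalysed intramolecular C–O coupling (Buchwald–Hartwig etherification) of the tertiary alkoxide with the aryl chloride closes the dihydropyran ring at the aryl carbon, so the C2–O bond and the C2 configuration are untouched and a tertiary alkoxide cannot undergo β-hydride elimination.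

Step 14
Reactants: 24 {[(2R)-2,8-dimethyl-2-{(3E,7E)-4-methyl-8-[2-(3-methylbut-2-en-1-yl)-1,3-dithian-2-yl]nona-3,7-dien-1-yl}chroman-6-yl]oxy}triisopropylsilane
Product: 25 (6E,10E)-13-{(2R)-2,8-dimethyl-6-[(triisopropylsilyl)oxy]chroman-2-yl}-2,6,10-trimethyltrideca-2,6,10-trien-5-one
Conditions: MeI (excess), CaCO3, MeCN/H2O (9:1), 45 °C
Reagents that add atoms: water, O
Why: Alkylative hydrolysis of the dithiane (S-methylation, ring opening and capture by water) under carbonate buffering should unveil the C9′ enone without migration of the β,γ-double bond.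

Step 15
Reactants: 25 (6E,10E)-13-{(2R)-2,8-dimethyl-6-[(triisopropylsilyl)oxy]chroman-2-yl}-2,6,10-trimethyltrideca-2,6,10-trien-5-one
Product: 26 (6E,10E)-13-[(2R)-6-hydroxy-2,8-dimethylchroman-2-yl]-2,6,10-trimethyltrideca-2,6,10-trien-5-one
Conditions: TBAF, AcOH (1:1), THF, 0 °C
Reagents that add atoms: none
Why: Fluoride-mediated desilylation of the aryl silyl ether, buffered with acetic acid so that the base-sensitive β,γ-unsaturated ketone is not isomerised.

**Compound list**

1 | 4-chloro-3,5-dimethylphenol | Cc1cc(O)cc(C)c1Cl | starting material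
2 | (4-chloro-3,5-dimethylphenoxy)triisopropylsilane | Cc1cc(O[Si](C(C)C)(C(C)C)C(C)C)cc(C)c1Cl | intermediate
3 | [3-(bromomethyl)-4-chloro-5-methylphenoxy]triisopropylsilane | BrCc1cc(O[Si](C(C)C)(C(C)C)C(C)C)cc(C)c1Cl | intermediate
4 | (R)-propylene oxide | C[C@@H]1CO1 | starting material
5 | {2-chloro-3-methyl-5-[(triisopropylsilyl)oxy]benzyl}magnesium bromide | Br[Mg]Cc1cc(O[Si](C(C)C)(C(C)C)C(C)C)cc(C)c1Cl | intermediate (not isolated)
6 | (R)-4-{2-chloro-3-methyl-5-[(triisopropylsilyl)oxy]phenyl}butan-2-ol | C[C@@H](O)CCc1cc(O[Si](C(C)C)(C(C)C)C(C)C)cc(C)c1Cl | intermediate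
7 | (S)-4-{2-chloro-3-methyl-5-[(triisopropylsilyl)oxy]phenyl}butan-2-yl 2,4,6-triisopropylbenzoate | C[C@H](OC(=O)c1c(C(C)C)cc(C(C)C)cc1C(C)C)CCc1cc(O[Si](C(C)C)(C(C)C)C(C)C)cc(C)c1Cl | intermediate
8 | geranyl acetate, (2E)-3,7-dimethylocta-2,6-dien-1-yl acetate | CC(C)=CCC/C(C)=C/COC(C)=O | starting material
9 | (2E,6E)-3,7-dimethyl-8-oxoocta-2,6-dien-1-yl acetate | O=C/C(C)=C/CC/C(C)=C/COC(C)=O | intermediate
10 | (2E,6E)-7-(1,3-dithian-2-yl)-3-methylocta-2,6-dien-1-yl acetate | CC(=O)OC/C=C(C)/CC/C=C(C)/C1SCCCS1 | intermediate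
11 | (2E,6E)-7-(1,3-dithian-2-yl)-3-methylocta-2,6-dien-1-ol | OC/C=C(C)/CC/C=C(C)/C1SCCCS1 | intermediate
12 | prenyl bromide, 1-bromo-3-methylbut-2-ene | CC(C)=CCBr | starting material
13 | dilithio derivative of 11 (lithium alkoxide and 2-lithio-1,3-dithiane) | [Li]OC/C=C(C)/CC/C=C(C)/C1([Li])SCCCS1 | intermediate (not isolated)
14 | (2E,6E)-3-methyl-7-[2-(3-methylbut-2-en-1-yl)-1,3-dithian-2-yl]octa-2,6-dien-1-ol | OC/C=C(C)/CC/C=C(C)/C1(CC=C(C)C)SCCCS1 | intermediate
15 | 2-[(2E,6E)-8-bromo-6-methylocta-2,6-dien-2-yl]-2-(3-methylbut-2-en-1-yl)-1,3-dithiane | BrC/C=C(C)/CC/C=C(C)/C1(CC=C(C)C)SCCCS1 | intermediate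
16 | bis[(pinacolato)boryl]methane | CC1(C)OB(CB2OC(C)(C)C(C)(C)O2)OC1(C)C | starting material
17 | 4,4,5,5-tetramethyl-2-{(3E,7E)-4-methyl-8-[2-(3-methylbut-2-en-1-yl)-1,3-dithian-2-yl]nona-3,7-dien-1-yl}-1,3,2-dioxaborolane | CC1(C)OB(CC/C=C(C)/CC/C=C(C)/C2(CC=C(C)C)SCCCS2)OC1(C)C | intermediate
18 | {(3E,7E)-4-methyl-8-[2-(3-methylbut-2-en-1-yl)-1,3-dithian-2-yl]nona-3,7-dien-1-yl}boronic acid | OB(O)CC/C=C(C)/CC/C=C(C)/C1(CC=C(C)C)SCCCS1 | intermediate (not isolated)
19 | 5,5-dimethyl-2-{(3E,7E)-4-methyl-8-[2-(3-methylbut-2-en-1-yl)-1,3-dithian-2-yl]nona-3,7-dien-1-yl}-1,3,2-dioxaborinane | CC1(C)COB(CC/C=C(C)/CC/C=C(C)/C2(CC=C(C)C)SCCCS2)OC1 | intermediate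
20 | (S)-α-lithiated benzoate derived from 7 | C[C@]([Li])(OC(=O)c1c(C(C)C)cc(C(C)C)cc1C(C)C)CCc1cc(O[Si](C(C)C)(C(C)C)C(C)C)cc(C)c1Cl | intermediate (not isolated)
21 | lithium boronate complex of 20 and 19 | [Li+].C[C@]([B-]1(CC/C=C(C)/CC/C=C(C)/C2(CC=C(C)C)SCCCS2)OCC(C)(C)CO1)(OC(=O)c1c(C(C)C)cc(C(C)C)cc1C(C)C)CCc1cc(O[Si](C(C)C)(C(C)C)C(C)C)cc(C)c1Cl | intermediate (not isolated)
22 | 2-[(3S,6E,10E)-1-{2-chloro-3-methyl-5-[(triisopropylsilyl)oxy]phenyl}-3,7-dimethyl-11-[2-(3-methylbut-2-en-1-yl)-1,3-dithian-2-yl]dodeca-6,10-dien-3-yl]-5,5-dimethyl-1,3,2-dioxaborinane | C[C@](CC/C=C(C)/CC/C=C(C)/C1(CC=C(C)C)SCCCS1)(B1OCC(C)(C)CO1)CCc1cc(O[Si](C(C)C)(C(C)C)C(C)C)cc(C)c1Cl | intermediate (not isolated)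
23 | (3R,6E,10E)-1-{2-chloro-3-methyl-5-[(triisopropylsilyl)oxy]phenyl}-3,7-dimethyl-11-[2-(3-methylbut-2-en-1-yl)-1,3-dithian-2-yl]dodeca-6,10-dien-3-ol | C[C@](CC/C=C(C)/CC/C=C(C)/C1(CC=C(C)C)SCCCS1)(O)CCc1cc(O[Si](C(C)C)(C(C)C)C(C)C)cc(C)c1Cl | intermediate
24 | {[(2R)-2,8-dimethyl-2-{(3E,7E)-4-methyl-8-[2-(3-methylbut-2-en-1-yl)-1,3-dithian-2-yl]nona-3,7-dien-1-yl}chroman-6-yl]oxy}triisopropylsilane | C[C@@]1(CC/C=C(C)/CC/C=C(C)/C2(CC=C(C)C)SCCCS2)CCc2cc(O[Si](C(C)C)(C(C)C)C(C)C)cc(C)c2O1 | intermediate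
25 | (6E,10E)-13-{(2R)-2,8-dimethyl-6-[(triisopropylsilyl)oxy]chroman-2-yl}-2,6,10-trimethyltrideca-2,6,10-trien-5-one | C[C@@]1(CC/C=C(C)/CC/C=C(C)/C(=O)CC=C(C)C)CCc2cc(O[Si](C(C)C)(C(C)C)C(C)C)cc(C)c2O1 | intermediate
26 | (6E,10E)-13-[(2R)-6-hydroxy-2,8-dimethylchroman-2-yl]-2,6,10-trimethyltrideca-2,6,10-trien-5-one | CC(C)=CCC(=O)/C(C)=C/CC/C(C)=C/CC[C@]1(C)CCc2cc(O)cc(C)c2O1 | target

**Summary**

Total step count: 15. Longest linear sequence: 11 steps (steps 5–15, from geranyl acetate); the aryl branch (steps 1–4) joins at step 12.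

**Steps most likely to fail**

1. Step 12. The unactivated secondary benzoate may be deprotonated too slowly, so that benzylic or ring metalation of the chloroarene competes. The hindered boronate complex may also revert instead of rearranging, giving low conversion or loss of stereochemical fidelity. Fallback: the same bond is made by a ligand-controlled carbonyl addition. Alcohol 6 is oxidised (Dess–Martin periodinane, NaHCO3, CH2Cl2) to 4-{2-chloro-3-methyl-5-[(triisopropylsilyl)oxy]phenyl}butan-2-one F1. Boronate 17 is oxidised (NaOH, H2O2, THF) to (3E,7E)-4-methyl-8-[2-(3-methylbut-2-en-1-yl)-1,3-dithian-2-yl]nona-3,7-dien-1-ol F2, converted (I2, PPh3, imidazole) into the corresponding primary iodide F3 and inserted with magnesium (Et2O) to the alkylmagnesium iodide F4. F4 is added to F1 at −78 °C in the presence of a stoichiometric chiral tridentate diamino-phenol ligand derived from trans-1,2-diaminocyclohexane (asymmetric Grignard 1,2-addition to a ketone). This should give tertiary alcohol 23, where the route is rejoined; enantiomeric enrichment by preparative chiral chromatography is available at that stage if facial discrimination between methyl and arylethyl is insufficient.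

2. Step 13. The chelating dithiane sulfur may deactivate the palladium catalyst, and oxidative addition into the di-ortho-substituted, electron-rich C–Cl bond may be slow, so that cyclisation stalls or hydrodechlorination takes over. Fallback: the sulfur is removed before the ring closure and the ketone is carried at the alcohol oxidation level. Compound 23 is treated with MeI/CaCO3 in aqueous MeCN to give (6E,10E,13R)-15-{2-chloro-3-methyl-5-[(triisopropylsilyl)oxy]phenyl}-13-hydroxy-2,6,10,13-tetramethylpentadeca-2,6,10-trien-5-one F5. Luche reduction (NaBH4, CeCl3, MeOH) gives the corresponding 5,13-diol F6 (mixture of epimers at the carbinol that is later re-oxidised). Palladium-catalysed C–O cyclisation of this sulfur-free substrate gives the chroman allylic alcohol F7, and MnO2 in CH2Cl2 oxidises the allylic alcohol to enone 25, where the route is rejoined.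

3. Step 2. Over-bromination (second methyl group or dibromomethyl) and electrophilic ring bromination ortho to the silyloxy group may erode the yield of the monobromide. Fallback: halogenation is avoided by lateral metalation. Silyl ether 2 is deprotonated at one benzylic methyl group with nBuLi/KOtBu (THF, −78 °C) to the benzylpotassium compound F8, which is transmetalated with MgBr2·OEt2 to Grignard reagent 5, where the route is rejoined before the copper-catalysed opening of 4.

**Further compounds**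

F1 | step 12 | 4-{2-chloro-3-methyl-5-[(triisopropylsilyl)oxy]phenyl}butan-2-one | CC(=O)CCc1cc(O[Si](C(C)C)(C(C)C)C(C)C)cc(C)c1Cl
F2 | step 12 | (3E,7E)-4-methyl-8-[2-(3-methylbut-2-en-1-yl)-1,3-dithian-2-yl]nona-3,7-dien-1-ol | OCC/C=C(C)/CC/C=C(C)/C1(CC=C(C)C)SCCCS1
F3 | step 12 | 2-[(2E,6E)-9-iodo-6-methylnona-2,6-dien-2-yl]-2-(3-methylbut-2-en-1-yl)-1,3-dithiane | ICC/C=C(C)/CC/C=C(C)/C1(CC=C(C)C)SCCCS1
F4 | step 12 | {(3E,7E)-4-methyl-8-[2-(3-methylbut-2-en-1-yl)-1,3-dithian-2-yl]nona-3,7-dien-1-yl}magnesium iodide | I[Mg]CC/C=C(C)/CC/C=C(C)/C1(CC=C(C)C)SCCCS1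
F5 | step 13 | (6E,10E,13R)-15-{2-chloro-3-methyl-5-[(triisopropylsilyl)oxy]phenyl}-13-hydroxy-2,6,10,13-tetramethylpentadeca-2,6,10-trien-5-one | C[C@](CC/C=C(C)/CC/C=C(C)/C(=O)CC=C(C)C)(O)CCc1cc(O[Si](C(C)C)(C(C)C)C(C)C)cc(C)c1Cl
F6 | step 13 | (6E,10E,13R)-15-{2-chloro-3-methyl-5-[(triisopropylsilyl)oxy]phenyl}-2,6,10,13-tetramethylpentadeca-2,6,10-triene-5,13-diol (epimers at C5) | C[C@](CC/C=C(C)/CC/C=C(C)/C(O)CC=C(C)C)(O)CCc1cc(O[Si](C(C)C)(C(C)C)C(C)C)cc(C)c1Cl
F7 | step 13 | (6E,10E)-13-{(2R)-2,8-dimethyl-6-[(triisopropylsilyl)oxy]chroman-2-yl}-2,6,10-trimethyltrideca-2,6,10-trien-5-ol (epimers at C5) | C[C@@]1(CC/C=C(C)/CC/C=C(C)/C(O)CC=C(C)C)CCc2cc(O[Si](C(C)C)(C(C)C)C(C)C)cc(C)c2O1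
F8 | step 2 | {2-chloro-3-methyl-5-[(triisopropylsilyl)oxy]benzyl}potassium | [K]Cc1cc(O[Si](C(C)C)(C(C)C)C(C)C)cc(C)c1Cl
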